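All runs are calculated from invented constants, noise included.

Per hour is my unit: each rate below is the share of the substrate charged, as target, lost in an hour.

| flask | substrate | reagent | temperature | remark | time |
|---|---|---|---|---|---|
| Tuesday's | 0.49 M | 0.98 M | 5 °C | the very flask that is asked about, followed so far |  |
| flask | 0.49 M | 0.980 M | 5 °C |  | 30 h |

Tuesday's run (percent of the substrate charged): time / h: target / % = 2.50: 19.4; 6.00: 13.9; 12.0: 11.1; 30.0: 9.8

(readings scatter by 0.3 percentage points)

- what is taken out of target is counted as made
- the earlier runs do not show what temperature does; that part of a forecast is a guess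
- additions bring no volume worth counting

- ash: change nothing and wait 10 h more
- maple: at 30 h add reagent, 50.0 % of the amount charged, then wait 10 h
- oak: at 30 h raise the temperature by 25 K, then wait 10 h
- birch: at 30 h take out 90 % of the target then present, then wait 10 h

- target, in percent of the substrate first charged, at 30 h
- which option adds most target ("none" when 2 percentage points or less is all one gets) (ash / maple / oak / birch / none)
- target present, with what was taken out counted in, in percent of the substrate first charged, after ash
- target present, with what was taken out counted in, in percent of the substrate first charged, after oak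

I follow the rate of Tuesday's flask, the flask asked about, and leave its concentrations aside. Each rate below is the fall of target between two readings, over the hours between them.

| Between | Rate | Slower than the rate before by |
|---|---|---|
| 2.50 h and 6.00 h | 0.0157 h⁻¹ | |
| 6.00 h and 12.0 h | 0.00467 h⁻¹ | 3.36 |
| 12.0 h and 30.0 h | 7.22 × 10⁻⁴ h⁻¹ | 6.46 |

The readings do not say what slows the rate. They do show how fast it slows. I let the rate r decay as e^(−λt), with the slowing constant λ read from the last two rows: 0.155 h⁻¹. This gives the halving time of the rate, ln(2)/λ = 4.46 h. It is a reading and carries their scatter.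

Summed over a time τ, such a rate gives a fall of (r/λ)(1 − e^(−λτ)). By 30.0 h, Tuesday's flask has passed 6.73 halvings, and r is down to 1.78 × 10⁻⁴ h⁻¹. So I expect a further 10 h to lose 0.09 percentage points, less than the scatter of 0.3 points. My reckoning therefore keeps "now" at the last reading, 9.8 %, and ash gains nothing. The readings show no temperature, so I put no number on oak.

The forecast gives 9.8 % for now, 9.7 % after ash and birch as best. For oak it gives 12 %, within 9.3 % to 20 %, saying “heating probably favours dissociation”.

The flask gives 9.82 % now and 9.78 % after ash, a loss of 0.038 points. Oak reaches 29.8 %, above the forecast's range, so the best option is oak, which adds 20 points.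

    intermediate ⇌ target + by-product (K = 0.340 M, k = 0.0202 min⁻¹, Ea = 85.0 kJ mol⁻¹, ΔH = −24.0 kJ mol⁻¹)
    substrate + reagent ⇌ intermediate (K = 1.17 L mol⁻¹, k = 0.0111 L mol⁻¹ min⁻¹, Ea = 52.0 kJ mol⁻¹, ΔH = 37.0 kJ mol⁻¹)
    target ⇌ isomer of the product (K = 7.20, k = 0.0105 min⁻¹, Ea = 97.0 kJ mol⁻¹, ΔH = −82.0 kJ mol⁻¹)
    crystals ⇌ by-product, rate k4*(cs4 - [by-product]) while solid is left; crystals form when [by-product] > cs4 (solubility = 0.270 M, k = 0.237 min⁻¹)
    (constants at 5 °C)

The further case is the same flask run at −10 °C. At 30.0 h it holds target 18.6 % and substrate 40.6 %, close to the 5 °C flask at 3.00 h, with 18.9 % and 38.2 %. Counted in 4.46 h, the halving time read at 5 °C, the 5 °C flask had passed 0.673 halvings at that moment and 6.73 by 30.0 h. So in target and substrate the flask at −10 °C stands after 30 h near the first count, and the halving time stays a 5 °C reading. Its isomer of the product stands at 29.0 %, against 70.1 % in the 5 °C flask at 30.0 h.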